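**Plan**

Numbering is germacranolide: carbocycle C1–C10, lactone O–C6/C7–C11–C12(=O), C13 the exocyclic CH2, C14 the methyl on C10, C15 the formyl carbon on C4.
Retrosynthetic cuts, in order: C15 aldehyde to alcohol; C1–O–C10 oxirane to the (E)-C1=C10 olefin; C8 tiglate and C11=C13; C8–OH to C8=O to C8–NO2; the ten-membered ring at C8–C9; then C7–C8 (nitromethane to a butenolide), C6–C7 (propiolate to the C6 aldehyde), C4–C5 (lactone enolate alkylation) and C1=C10 (Wittig).
Enabling feature: C8 bears oxygen and sits next to the lactone carbon C7, so it can be carried as a nitro group (masked carbonyl, nucleophilic as its nitronate), while C9 is the allylic CH2 of the C1=C10 olefin that becomes the oxirane, so it can be the terminus of a π-allyl unit; the two naturally electrophilic carbons are joined by reversing the polarity of C8, with the trans γ-lactone ring already in place.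
Forward order: chiral γ-lactone (C2), isobutenyl lactone, α-alkylation (C4), reductive opening and silylation, C6 aldehyde, butenolide ring, nitro lactone, allylic oxidation and carbonate, ten-membered carbocycle, Nef and reduction, methylenation and tiglate, desilylation, oxirane ring last, C15 oxidation.
Stereochemistry: C2 from the chiral pool; C4 by 1,3-induction in the lactone alkylation; C6 by catalyst-controlled alkynylation; C7 by anti conjugate addition; C8 by oxazaborolidine-controlled reduction; C1/C10 by hydroxyl-directed epoxidation of the E olefin.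

Key step: step 12

Remark (assumption): the (S,S)-antipode of ProPhenol is taken to give the 4R carbinol in step 7; if the sense of induction is the opposite, the (R,R)-ligand is used.

**Route**

Step 1
Reactants: 1 (S)-5-(hydroxymethyl)dihydrofuran-2(3H)-one
Product: 2 (S)-5-oxotetrahydrofuran-2-carbaldehyde
Conditions: Dess–Martin periodinane, CH2Cl2, 0 °C to rt, non-aqueous work-up
Reagents that add atoms: none
Why: Dess–Martin oxidation converts the primary alcohol to the aldehyde under non-basic, anhydrous conditions that leave the lactone and the adjacent C2 stereocentre untouched.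

Step 2
Reactants: 2 (S)-5-oxotetrahydrofuran-2-carbaldehyde; 3 isopropyltriphenylphosphonium iodide
Product: 5 (S)-5-(2-methylprop-1-en-1-yl)dihydrofuran-2(3H)-one, via isopropylidenetriphenylphosphorane 4 (not isolated)
Conditions: 3, n-BuLi, THF, 0 °C; then 2, −78 °C to rt
Reagents that add atoms: isopropyltriphenylphosphonium iodide (3), CC(C)[P+](c1ccccc1)(c1ccccc1)c1ccccc1.[I-]
Why: Wittig olefination with the non-stabilised isopropylidene ylide at low temperature installs C1=C10 together with C9 and C14 as a gem-dimethyl olefin, so that no olefin geometry has to be controlled at this stage and the α-oxy aldehyde is consumed before it can epimerise.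

Step 3
Reactants: 5 (S)-5-(2-methylprop-1-en-1-yl)dihydrofuran-2(3H)-one; 6 tert-butyl bromoacetate
Product: 8 tert-butyl 2-[(3S,5S)-5-(2-methylprop-1-en-1-yl)-2-oxooxolan-3-yl]acetate, via lithium lactone enolate 7 (not isolated)
Conditions: LiN(SiMe3)2 (1.05 equiv), THF, −78 °C; then 6, −78 to −40 °C
Reagents that add atoms: tert-butyl bromoacetate (6), CC(C)(C)OC(=O)CBr
Why: Alkylation of the lithium lactone enolate with the reactive α-bromo ester occurs on the ring face opposite the C2 alkenyl group (1,3-induction in the five-membered enolate), which sets C4 trans to C2 as the target requires.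

Step 4
Reactants: 8 tert-butyl 2-[(3S,5S)-5-(2-methylprop-1-en-1-yl)-2-oxooxolan-3-yl]acetate
Product: 9 tert-butyl (3S,5S)-5-hydroxy-3-(hydroxymethyl)-7-methyloct-6-enoate
Conditions: LiBH4 (1.2 equiv), THF, 0 °C
Reagents that add atoms: none
Why: LiBH4 reduces the lactone to the 1,4-diol chemoselectively in the presence of the hindered tert-butyl ester (ester-selective hydride reduction), freeing C15–OH and C2–OH without touching either stereocentre.

Step 5
Reactants: 9 tert-butyl (3S,5S)-5-hydroxy-3-(hydroxymethyl)-7-methyloct-6-enoate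
Product: 10 tert-butyl (3S,5S)-5-[(tert-butyldimethylsilyl)oxy]-3-{[(tert-butyldimethylsilyl)oxy]methyl}-7-methyloct-6-enoate
Conditions: TBSCl (2.5 equiv), imidazole, DMF, rt
Reagents that add atoms: tert-butyldimethylsilyl chloride (TBSCl), CC(C)(C)[Si](C)(C)Cl
Why: Standard silylation protects both hydroxyls as TBS ethers in one operation so that they can later be released together.

Step 6
Reactants: 10 tert-butyl (3S,5S)-5-[(tert-butyldimethylsilyl)oxy]-3-{[(tert-butyldimethylsilyl)oxy]methyl}-7-methyloct-6-enoate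
Product: 11 (3S,5S)-5-[(tert-butyldimethylsilyl)oxy]-3-{[(tert-butyldimethylsilyl)oxy]methyl}-7-methyloct-6-enal
Conditions: i-Bu2AlH (1.2 equiv), CH2Cl2, −78 °C; aq. KNaC4H4O6 work-up
Reagents that add atoms: none
Why: Low-temperature i-Bu2AlH reduction stops at the tetrahedral aluminate, which collapses to the C6 aldehyde on work-up (partial ester reduction).

Step 7
Reactants: 11 (3S,5S)-5-[(tert-butyldimethylsilyl)oxy]-3-{[(tert-butyldimethylsilyl)oxy]methyl}-7-methyloct-6-enal; 12 methyl propiolate
Product: 13 methyl (4R,6R,8S)-8-[(tert-butyldimethylsilyl)oxy]-6-{[(tert-butyldimethylsilyl)oxy]methyl}-4-hydroxy-10-methylundec-9-en-2-ynoate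
Conditions: Me2Zn (3 equiv), (S,S)-ProPhenol (20 mol %), Ph3P=O (40 mol %), toluene, 4 °C
Reagents that add atoms: methyl propiolate (12), COC(=O)C#C
Why: Catalytic asymmetric alkynylation with the dinuclear zinc–ProPhenol catalyst adds the zinc acetylide of methyl propiolate to one face of the aldehyde, setting C6 (R) by catalyst control since the remote C4 centre exerts little bias.

Step 8
Reactants: 13 methyl (4R,6R,8S)-8-[(tert-butyldimethylsilyl)oxy]-6-{[(tert-butyldimethylsilyl)oxy]methyl}-4-hydroxy-10-methylundec-9-en-2-ynoate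
Product: 15 (5R)-5-[(2R,4S)-4-[(tert-butyldimethylsilyl)oxy]-2-{[(tert-butyldimethylsilyl)oxy]methyl}-6-methylhept-5-en-1-yl]furan-2(5H)-one, via (Z)-hydroxy enoate 14 (not isolated)
Conditions: H2 (1 atm), Pd/CaCO3 poisoned with Pb(OAc)2, quinoline, EtOAc, rt; then PPTS (cat.), toluene, 50 °C
Reagents that add atoms: none
Why: Semihydrogenation of the ynoate over poisoned palladium gives the (Z)-γ-hydroxy enoate, whose cis geometry allows lactonisation to the butenolide (alkyne semireduction then transesterification), leaving the trisubstituted olefin intact.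

Step 9
Reactants: 15 (5R)-5-[(2R,4S)-4-[(tert-butyldimethylsilyl)oxy]-2-{[(tert-butyldimethylsilyl)oxy]methyl}-6-methylhept-5-en-1-yl]furan-2(5H)-one; 16 nitromethane
Product: 17 (4R,5R)-5-[(2R,4S)-4-[(tert-butyldimethylsilyl)oxy]-2-{[(tert-butyldimethylsilyl)oxy]methyl}-6-methylhept-5-en-1-yl]-4-(nitromethyl)oxolan-2-one
Conditions: CH3NO2 (10 equiv), DBU (0.2 equiv), THF, 0 °C to rt
Reagents that add atoms: nitromethane (16), C[N+](=O)[O-]
Why: Base-catalysed Michael addition of nitromethane to the butenolide occurs anti to the C6 substituent, setting C7 with the trans relationship of the target lactone and introducing C8 at the nitro oxidation level.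

Step 10
Reactants: 17 (4R,5R)-5-[(2R,4S)-4-[(tert-butyldimethylsilyl)oxy]-2-{[(tert-butyldimethylsilyl)oxy]methyl}-6-methylhept-5-en-1-yl]-4-(nitromethyl)oxolan-2-one
Product: 18 (4R,5R)-5-[(2R,4S,5E)-4-[(tert-butyldimethylsilyl)oxy]-2-{[(tert-butyldimethylsilyl)oxy]methyl}-7-hydroxy-6-methylhept-5-en-1-yl]-4-(nitromethyl)oxolan-2-one
Conditions: SeO2 (0.5 equiv), t-BuOOH (3 equiv), salicylic acid (cat.), CH2Cl2, rt
Reagents that add atoms: selenium dioxide, O=[Se]=O; tert-butyl hydroperoxide, CC(C)(C)OO
Why: SeO2-mediated allylic oxidation (ene reaction then 2,3-sigmatropic shift) hydroxylates selectively the methyl group trans to C2 on the more substituted olefin terminus, giving the (E)-allylic alcohol that fixes the C1=C10 geometry and activates C9.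

Step 11
Reactants: 18 (4R,5R)-5-[(2R,4S,5E)-4-[(tert-butyldimethylsilyl)oxy]-2-{[(tert-butyldimethylsilyl)oxy]methyl}-7-hydroxy-6-methylhept-5-en-1-yl]-4-(nitromethyl)oxolan-2-one
Product: 19 (2E,4S,6R)-4-[(tert-butyldimethylsilyl)oxy]-6-{[(tert-butyldimethylsilyl)oxy]methyl}-2-methyl-7-[(2R,3R)-3-(nitromethyl)-5-oxooxolan-2-yl]hept-2-en-1-yl methyl carbonate
Conditions: ClCO2Me, pyridine, CH2Cl2, 0 °C
Reagents that add atoms: methyl chloroformate, COC(=O)Cl
Why: Acylation of the primary allylic alcohol with methyl chloroformate under weakly basic conditions (pyridine does not deprotonate the nitroalkane appreciably) gives the carbonate leaving group needed for base-free ionisation.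

Step 12
Reactants: 19 (2E,4S,6R)-4-[(tert-butyldimethylsilyl)oxy]-6-{[(tert-butyldimethylsilyl)oxy]methyl}-2-methyl-7-[(2R,3R)-3-(nitromethyl)-5-oxooxolan-2-yl]hept-2-en-1-yl methyl carbonate
Product: 20 8-nitro-2,15-bis[(tert-butyldimethylsilyl)oxy]germacr-1(10)E-en-12,6-olide (C8 epimer mixture)
Conditions: Pd2(dba)3·CHCl3 (5 mol %), dppe (12 mol %), THF, 50 °C, syringe-pump addition to 0.003 M, no added base
Reagents that add atoms: none
Why: Oxidative addition of zerovalent palladium to the allylic carbonate with loss of CO2 gives a syn π-allyl complex of divalent palladium spanning C9–C10–C1 and one equivalent of methoxide, which deprotonates only the CH2NO2 group (far more acidic than the lactone α-CH2), and the nitronate carbon C8 then attacks the unsubstituted terminus C9 on the face opposite palladium to form the C8–C9 bond and release the catalyst. The closest known reaction type is the Tsuji–Trost allylic alkylation of nitroalkanes with allylic carbonates under neutral conditions, run here in its macrocyclising mode at high dilution. The ten-membered carbocycle is closed in the endo sense with respect to the allyl unit (all three allyl carbons in the ring, attack at the distal CH2 terminus), the competing eight-membered exo closure at C1 being disfavoured because C1 is secondary and flanked by the silyloxy-bearing C2. The only new stereocentre, C8, is formed as an epimer mixture that is of no consequence because the next step converts it to the carbonyl, while the C1=C10 geometry should stay E because the (E)-carbonate ionises to the syn complex and syn–anti exchange would need σ-bonding at the hindered C1. The step needs C- over O-allylation of the nitronate, which the reversibility of O-allylation under palladium catalysis secures, and cyclisation over oligomerisation, which slow addition to a dilute catalyst solution secures. The polarity reversal is what makes the closure possible, since C8 and C9 are both electrophilic in the natural sense (a carbinol carbon and an allylic terminus) and the nitro group turns C8 into a soft carbon nucleophile that is later unmasked to the carbonyl.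

Step 13
Reactants: 20 8-nitro-2,15-bis[(tert-butyldimethylsilyl)oxy]germacr-1(10)E-en-12,6-olide (C8 epimer mixture)
Product: 22 8-oxo-2,15-bis[(tert-butyldimethylsilyl)oxy]germacr-1(10)E-en-12,6-olide, via potassium nitronate 21 (not isolated)
Conditions: KOt-Bu (1.05 equiv), THF, 0 °C; then TiCl3 (20% aq., 6 equiv), NH4OAc buffer (pH 5–6), THF/H2O, 0 °C to rt
Reagents that add atoms: water, O
Why: Nef reaction in its reductive variant, in which the nitronate is reduced by trivalent titanium to the imine that hydrolyses at buffered pH to the C8 ketone without base that could eliminate the β-acyloxy group or move the β,γ-olefin into conjugation.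

Step 14
Reactants: 22 8-oxo-2,15-bis[(tert-butyldimethylsilyl)oxy]germacr-1(10)E-en-12,6-olide
Product: 23 (8S)-8-hydroxy-2,15-bis[(tert-butyldimethylsilyl)oxy]germacr-1(10)E-en-12,6-olide
Conditions: (R)-2-methyl-CBS-oxazaborolidine (0.3 equiv), catecholborane (1.5 equiv), toluene, −78 °C
Reagents that add atoms: none
Why: Corey–Bakshi–Shibata reduction in which the (R)-oxazaborolidine treats the α-branched C7 side as the large group should deliver hydride to the face that gives the (8S)-alcohol (cis to the C6 oxygen), while catecholborane at −78 °C leaves lactone and olefin untouched.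

Step 15
Reactants: 23 (8S)-8-hydroxy-2,15-bis[(tert-butyldimethylsilyl)oxy]germacr-1(10)E-en-12,6-olide
Product: 27 (8S)-8-hydroxy-2,15-bis[(tert-butyldimethylsilyl)oxy]germacra-1(10)E,11(13)-dien-12,6-olide, via dilithium alkoxide enolate 24 (not isolated), via C13 dimethylamino Mannich base 25 (not isolated), via C13 trimethylammonium iodide 26 (not isolated)
Conditions: LiN(i-Pr)2 (2.5 equiv), THF, −78 °C; CH2=NMe2+ I−, −78 to 0 °C; then MeI, CH2Cl2/MeOH, rt; then aq. NaHCO3, EtOAc, rt
Reagents that add atoms: dimethylmethyleneiminium iodide, C=[N+](C)C.[I-]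
Why: Mannich-type α-methylenation in which the lactone enolate (generated beside the C8 alkoxide with excess amide base) is aminomethylated at C11 and quaternisation followed by mild base-induced elimination gives the exocyclic C11=C13 olefin, removing the transient C11 stereocentre.

Step 16
Reactants: 27 (8S)-8-hydroxy-2,15-bis[(tert-butyldimethylsilyl)oxy]germacra-1(10)E,11(13)-dien-12,6-olide; 28 tigloyl chloride
Product: 29 (8S)-8-[(E)-2-methylbut-2-enoyloxy]-2,15-bis[(tert-butyldimethylsilyl)oxy]germacra-1(10)E,11(13)-dien-12,6-olide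
Conditions: 28, pyridine, DMAP (cat.), CH2Cl2, 0 °C to rt
Reagents that add atoms: tigloyl chloride (28), C/C=C(\C)C(=O)Cl
Why: DMAP-catalysed acylation of the only free hydroxyl (C8) with the (E)-configured acid chloride installs the tiglate with retention at C8.

Step 17
Reactants: 29 (8S)-8-[(E)-2-methylbut-2-enoyloxy]-2,15-bis[(tert-butyldimethylsilyl)oxy]germacra-1(10)E,11(13)-dien-12,6-olide
Product: 30 (8S)-2,15-dihydroxy-8-[(E)-2-methylbut-2-enoyloxy]germacra-1(10)E,11(13)-dien-12,6-olide
Conditions: HF·pyridine, pyridine, THF, 0 °C to rt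
Reagents that add atoms: none
Why: Fluoride-mediated cleavage of both silyl ethers under buffered acidic conditions that the lactone, the two enoates and the trisubstituted olefin tolerate.

Step 18
Reactants: 30 (8S)-2,15-dihydroxy-8-[(E)-2-methylbut-2-enoyloxy]germacra-1(10)E,11(13)-dien-12,6-olide
Product: 31 (1R,10R)-1,10-epoxy-2,15-dihydroxy-8-[(E)-2-methylbut-2-enoyloxy]germacr-11(13)-en-12,6-olide
Conditions: VO(acac)2 (5 mol %), t-BuOOH (1.5 equiv, decane), CH2Cl2, 0 °C
Reagents that add atoms: tert-butyl hydroperoxide, CC(C)(C)OO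
Why: Hydroxyl-directed epoxidation in which the vanadium alkylperoxide bound to C2–OH delivers oxygen to the C1=C10 olefin on the face of that hydroxyl, which in the conformer that avoids allylic 1,3-strain with C14 is also the exposed outer face of the (E)-cyclodecene, setting C1 (R) and C10 (R), while the electron-poor methylene lactone and tiglate olefins do not react.

Step 19
Reactants: 31 (1R,10R)-1,10-epoxy-2,15-dihydroxy-8-[(E)-2-methylbut-2-enoyloxy]germacr-11(13)-en-12,6-olide
Product: 32 (1R,2S,4S,6R,7S,8S,10R)-1,10-epoxy-2-hydroxy-15-oxo-8-[(E)-2-methylbut-2-enoyloxy]germacr-11(13)-en-12,6-olide (target CNP0307768.2)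
Conditions: TEMPO (10 mol %), PhI(OAc)2 (1.2 equiv), CH2Cl2, rt
Reagents that add atoms: none
Why: Oxoammonium-mediated oxidation (TEMPO with PhI(OAc)2) is selective for the primary C15 alcohol over the hindered secondary C2 alcohol and should stop at the aldehyde because the trans disposition of C2–OH and C15 on the ring prevents lactol formation, and the neutral conditions do not epimerise C4.

**Compound list**

In 20–31 the centres C2, C4, C6 and C7 have the spatial arrangement of 32; the SMILES are authoritative.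

1 | (S)-5-(hydroxymethyl)dihydrofuran-2(3H)-one | O=C1O[C@H](CO)CC1 | starting material
2 | (S)-5-oxotetrahydrofuran-2-carbaldehyde | O=C1O[C@H](C=O)CC1 | intermediate
3 | isopropyltriphenylphosphonium iodide | CC(C)[P+](c1ccccc1)(c1ccccc1)c1ccccc1.[I-] | starting material
4 | isopropylidenetriphenylphosphorane | CC(C)=P(c1ccccc1)(c1ccccc1)c1ccccc1 | intermediate
5 | (S)-5-(2-methylprop-1-en-1-yl)dihydrofuran-2(3H)-one | O=C1O[C@H](C=C(C)C)CC1 | intermediate
6 | tert-butyl bromoacetate | CC(C)(C)OC(=O)CBr | starting material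
7 | lithium enolate of 5 | [Li+].[O-]C1=CC[C@@H](C=C(C)C)O1 | intermediate
8 | tert-butyl 2-[(3S,5S)-5-(2-methylprop-1-en-1-yl)-2-oxooxolan-3-yl]acetate | O=C1O[C@H](C=C(C)C)C[C@H]1CC(=O)OC(C)(C)C | intermediate
9 | tert-butyl (3S,5S)-5-hydroxy-3-(hydroxymethyl)-7-methyloct-6-enoate | CC(C)(C)OC(=O)C[C@@H](CO)C[C@H](O)C=C(C)C | intermediate
10 | tert-butyl (3S,5S)-5-[(tert-butyldimethylsilyl)oxy]-3-{[(tert-butyldimethylsilyl)oxy]methyl}-7-methyloct-6-enoate | CC(C)(C)OC(=O)C[C@@H](CO[Si](C)(C)C(C)(C)C)C[C@H](O[Si](C)(C)C(C)(C)C)C=C(C)C | intermediate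
11 | (3S,5S)-5-[(tert-butyldimethylsilyl)oxy]-3-{[(tert-butyldimethylsilyl)oxy]methyl}-7-methyloct-6-enal | O=CC[C@@H](CO[Si](C)(C)C(C)(C)C)C[C@H](O[Si](C)(C)C(C)(C)C)C=C(C)C | intermediate
12 | methyl propiolate | COC(=O)C#C | starting material
13 | methyl (4R,6R,8S)-8-[(tert-butyldimethylsilyl)oxy]-6-{[(tert-butyldimethylsilyl)oxy]methyl}-4-hydroxy-10-methylundec-9-en-2-ynoate | COC(=O)C#C[C@H](O)C[C@@H](CO[Si](C)(C)C(C)(C)C)C[C@H](O[Si](C)(C)C(C)(C)C)C=C(C)C | intermediate
14 | methyl (2Z,4R,6R,8S)-8-[(tert-butyldimethylsilyl)oxy]-6-{[(tert-butyldimethylsilyl)oxy]methyl}-4-hydroxy-10-methylundeca-2,9-dienoate | COC(=O)/C=C\[C@H](O)C[C@@H](CO[Si](C)(C)C(C)(C)C)C[C@H](O[Si](C)(C)C(C)(C)C)C=C(C)C | intermediate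
15 | (5R)-5-[(2R,4S)-4-[(tert-butyldimethylsilyl)oxy]-2-{[(tert-butyldimethylsilyl)oxy]methyl}-6-methylhept-5-en-1-yl]furan-2(5H)-one | O=C1C=C[C@@H](C[C@@H](CO[Si](C)(C)C(C)(C)C)C[C@H](O[Si](C)(C)C(C)(C)C)C=C(C)C)O1 | intermediate
16 | nitromethane | C[N+](=O)[O-] | starting material
17 | (4R,5R)-5-[(2R,4S)-4-[(tert-butyldimethylsilyl)oxy]-2-{[(tert-butyldimethylsilyl)oxy]methyl}-6-methylhept-5-en-1-yl]-4-(nitromethyl)oxolan-2-one | O=C1C[C@H](C[N+](=O)[O-])[C@@H](C[C@@H](CO[Si](C)(C)C(C)(C)C)C[C@H](O[Si](C)(C)C(C)(C)C)C=C(C)C)O1 | intermediate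
18 | (4R,5R)-5-[(2R,4S,5E)-4-[(tert-butyldimethylsilyl)oxy]-2-{[(tert-butyldimethylsilyl)oxy]methyl}-7-hydroxy-6-methylhept-5-en-1-yl]-4-(nitromethyl)oxolan-2-one | O=C1C[C@H](C[N+](=O)[O-])[C@@H](C[C@@H](CO[Si](C)(C)C(C)(C)C)C[C@H](O[Si](C)(C)C(C)(C)C)/C=C(\C)CO)O1 | intermediate
19 | (2E,4S,6R)-4-[(tert-butyldimethylsilyl)oxy]-6-{[(tert-butyldimethylsilyl)oxy]methyl}-2-methyl-7-[(2R,3R)-3-(nitromethyl)-5-oxooxolan-2-yl]hept-2-en-1-yl methyl carbonate | O=C1C[C@H](C[N+](=O)[O-])[C@@H](C[C@@H](CO[Si](C)(C)C(C)(C)C)C[C@H](O[Si](C)(C)C(C)(C)C)/C=C(\C)COC(=O)OC)O1 | intermediate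
20 | 8-nitro-2,15-bis[(tert-butyldimethylsilyl)oxy]germacr-1(10)E-en-12,6-olide (C8 epimer mixture) | C1C(=O)O[C@@H]2C[C@@H](CO[Si](C)(C)C(C)(C)C)C[C@H](O[Si](C)(C)C(C)(C)C)/C=C(\C)CC([N+](=O)[O-])[C@@H]12 | intermediate
21 | potassium nitronate of 20 | C1C(=O)O[C@@H]2C[C@@H](CO[Si](C)(C)C(C)(C)C)C[C@H](O[Si](C)(C)C(C)(C)C)/C=C(\C)CC(=[N+]([O-])[O-])[C@@H]12.[K+] | intermediate
22 | 8-oxo-2,15-bis[(tert-butyldimethylsilyl)oxy]germacr-1(10)E-en-12,6-olide | C1C(=O)O[C@@H]2C[C@@H](CO[Si](C)(C)C(C)(C)C)C[C@H](O[Si](C)(C)C(C)(C)C)/C=C(\C)CC(=O)[C@@H]12 | intermediate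
23 | (8S)-8-hydroxy-2,15-bis[(tert-butyldimethylsilyl)oxy]germacr-1(10)E-en-12,6-olide | C1C(=O)O[C@@H]2C[C@@H](CO[Si](C)(C)C(C)(C)C)C[C@H](O[Si](C)(C)C(C)(C)C)/C=C(\C)C[C@H](O)[C@@H]12 | intermediate
24 | dilithium C8 alkoxide / lactone enolate of 23 | [Li+].[Li+].C1=C([O-])O[C@@H]2C[C@@H](CO[Si](C)(C)C(C)(C)C)C[C@H](O[Si](C)(C)C(C)(C)C)/C=C(\C)C[C@H]([O-])[C@@H]12 | intermediate
25 | 13-(dimethylamino) Mannich base of 23 (C11 epimers) | CN(C)CC1C(=O)O[C@@H]2C[C@@H](CO[Si](C)(C)C(C)(C)C)C[C@H](O[Si](C)(C)C(C)(C)C)/C=C(\C)C[C@H](O)[C@@H]12 | intermediate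
26 | 13-(trimethylammonio) iodide from 25 | C[N+](C)(C)CC1C(=O)O[C@@H]2C[C@@H](CO[Si](C)(C)C(C)(C)C)C[C@H](O[Si](C)(C)C(C)(C)C)/C=C(\C)C[C@H](O)[C@@H]12.[I-] | intermediate
27 | (8S)-8-hydroxy-2,15-bis[(tert-butyldimethylsilyl)oxy]germacra-1(10)E,11(13)-dien-12,6-olide | C=C1C(=O)O[C@@H]2C[C@@H](CO[Si](C)(C)C(C)(C)C)C[C@H](O[Si](C)(C)C(C)(C)C)/C=C(\C)C[C@H](O)[C@@H]12 | intermediate
28 | tigloyl chloride, (E)-2-methylbut-2-enoyl chloride | C/C=C(\C)C(=O)Cl | starting material
29 | (8S)-8-[(E)-2-methylbut-2-enoyloxy]-2,15-bis[(tert-butyldimethylsilyl)oxy]germacra-1(10)E,11(13)-dien-12,6-olide | C=C1C(=O)O[C@@H]2C[C@@H](CO[Si](C)(C)C(C)(C)C)C[C@H](O[Si](C)(C)C(C)(C)C)/C=C(\C)C[C@H](OC(=O)/C(C)=C/C)[C@@H]12 | intermediate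
30 | (8S)-2,15-dihydroxy-8-[(E)-2-methylbut-2-enoyloxy]germacra-1(10)E,11(13)-dien-12,6-olide | C=C1C(=O)O[C@@H]2C[C@@H](CO)C[C@H](O)/C=C(\C)C[C@H](OC(=O)/C(C)=C/C)[C@@H]12 | intermediate
31 | (1R,10R)-1,10-epoxy-2,15-dihydroxy-8-[(E)-2-methylbut-2-enoyloxy]germacr-11(13)-en-12,6-olide | C=C1C(=O)O[C@@H]2C[C@@H](CO)C[C@H](O)[C@H]3O[C@]3(C)C[C@H](OC(=O)/C(C)=C/C)[C@@H]12 | intermediate
32 | (1R,2S,4S,6R,7S,8S,10R)-1,10-epoxy-2-hydroxy-15-oxo-8-[(E)-2-methylbut-2-enoyloxy]germacr-11(13)-en-12,6-olide (CNP0307768.2) | C=C1C(=O)O[C@@H]2C[C@@H](C=O)C[C@H](O)[C@H]3O[C@]3(C)C[C@H](OC(=O)/C(C)=C/C)[C@@H]12 | target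

**Step count**

Total steps: 19. Longest linear sequence: 19 steps (from 1; the route is fully linear).

**Steps most likely to fail, with fallbacks**

Step 12. The ten-membered ring closure is slow, so the π-allyl intermediate may oligomerise, eliminate to the diene, or lose the E geometry by syn–anti isomerisation before the nitronate attacks. The fallback sets out from 15 and comes back at 20. It makes the C8–C9 bond intermolecularly and closes the ring at C7–C8 by the conjugate addition instead. Allylic oxidation of 15 (SeO2, t-BuOOH, CH2Cl2) would give the (E)-allylic alcohol of the butenolide F1. Methyl chloroformate and pyridine would give the methyl carbonate F2. Tsuji–Trost allylation of excess nitromethane (Pd2(dba)3·CHCl3, PPh3, THF, rt) would give the homoallylic nitro butenolide F3 with the olefin geometry already locked. DBU in THF at high dilution would then effect the intramolecular nitro-Michael addition anti to the C6 side chain to give 20.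

Step 14. The conformational bias of the ten-membered ring may override reagent control so that hydride arrives on the wrong face of C8, and the β-acyloxy ketone may epimerise or eliminate if reduction is slow. The fallback sets out from 22 and comes back at 23. It accepts the intrinsic facial preference and corrects it by inversion. Reduction with NaBH4 and CeCl3·7H2O (MeOH/THF, −78 °C) would give the 8-epi alcohol F4. Mitsunobu inversion with chloroacetic acid (PPh3, DIAD, toluene, 0 °C to rt) would give the (8S)-chloroacetate F5. Selective cleavage of the chloroacetate with thiourea and NaHCO3 (EtOH, 50 °C) would give 23.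

Step 18. Oxygen may be delivered to the wrong olefin face if the macrocycle populates a conformer in which the C2 hydroxyl lies in the olefin plane and cannot direct. The fallback sets out from 30 and comes back at 31. It uses a two-step halohydrin route that places the oxirane oxygen on the face opposite to the one attacked by an electrophile. N-bromosuccinimide in THF/H2O at 0 °C would give, by anti addition with water entering at the tertiary C10, the C1-bromo C10-hydroxy bromohydrin F6. Ag2O in CH2Cl2 at rt would close it with inversion at C1 to give 31.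

**Further compounds**

F1 | step 12 | (5R)-5-[(2R,4S,5E)-4-[(tert-butyldimethylsilyl)oxy]-2-{[(tert-butyldimethylsilyl)oxy]methyl}-7-hydroxy-6-methylhept-5-en-1-yl]furan-2(5H)-one | O=C1C=C[C@@H](C[C@@H](CO[Si](C)(C)C(C)(C)C)C[C@H](O[Si](C)(C)C(C)(C)C)/C=C(\C)CO)O1
F2 | step 12 | (2E,4S,6R)-4-[(tert-butyldimethylsilyl)oxy]-6-{[(tert-butyldimethylsilyl)oxy]methyl}-2-methyl-7-[(2R)-5-oxo-2,5-dihydrofuran-2-yl]hept-2-en-1-yl methyl carbonate | O=C1C=C[C@@H](C[C@@H](CO[Si](C)(C)C(C)(C)C)C[C@H](O[Si](C)(C)C(C)(C)C)/C=C(\C)COC(=O)OC)O1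
F3 | step 12 | (5R)-5-[(2R,4S,5E)-4-[(tert-butyldimethylsilyl)oxy]-2-{[(tert-butyldimethylsilyl)oxy]methyl}-6-methyl-8-nitrooct-5-en-1-yl]furan-2(5H)-one | O=C1C=C[C@@H](C[C@@H](CO[Si](C)(C)C(C)(C)C)C[C@H](O[Si](C)(C)C(C)(C)C)/C=C(\C)CC[N+](=O)[O-])O1
F4 | step 14 | (8R)-8-hydroxy-2,15-bis[(tert-butyldimethylsilyl)oxy]germacr-1(10)E-en-12,6-olide (8-epi-23) | C1C(=O)O[C@@H]2C[C@@H](CO[Si](C)(C)C(C)(C)C)C[C@H](O[Si](C)(C)C(C)(C)C)/C=C(\C)C[C@@H](O)[C@@H]12
F5 | step 14 | (8S)-8-(chloroacetoxy)-2,15-bis[(tert-butyldimethylsilyl)oxy]germacr-1(10)E-en-12,6-olide | C1C(=O)O[C@@H]2C[C@@H](CO[Si](C)(C)C(C)(C)C)C[C@H](O[Si](C)(C)C(C)(C)C)/C=C(\C)C[C@H](OC(=O)CCl)[C@@H]12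
F6 | step 18 | 1-bromo-2,10,15-trihydroxy-8-[(E)-2-methylbut-2-enoyloxy]germacr-11(13)-en-12,6-olide (bromohydrin, Br at C1 anti to OH at C10) | C=C1C(=O)O[C@@H]2C[C@@H](CO)C[C@H](O)[C@H](Br)[C@](C)(O)C[C@H](OC(=O)/C(C)=C/C)[C@@H]12
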